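The route rests on reading ring C (C9a–C1–C12–C11–C10–C9) as a spent 2-amidofuran. N4 on C9a, ethyl on C10, oxygen on C11 and the tertiary carbinol C1 beside C9a are what is left when furan carbons C9a, C9, C10 and C11 add to an oxygen-bearing alkene C1=C12. One heating step forms C9a–C1 (ring B) and C11–C12 (ring C), opens the oxygen bridge to the C9=C9a enamide and the C11 ketone, and sets C1 and C10. Its precursor is a 3-ethylfuro[2,3-b]azepin-7-one (ring A) whose nitrogen carries an L-aspartate-derived chain (C3, C18, C2) ending in a triethylsilyl enol ether. Lactones D and E and lactam deoxygenation follow.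

Key step: step 14

Remark on numbering: Stemona numbering is used.
- Ring A = N4, C5–C9, C9a.
- Ring B = N4, C3, C2, C1, C9a.
- Ring C = C9a, C1, C12, C11, C10, C9.
- Lactone D = O, C11, C12, C13, C14.
- Lactone E = O, C18, C19, C20, C21.

Remarks on design:
- O1 carries SiEt3 and O18 carries SiPh2t-Bu, so the two oxygens can be freed separately.
- C1 is stored as a Weinreb amide until ring A is closed.
- Both furan α positions are brominated, because an electrophile cannot tell them apart.
- C12 is alkylated by a radical rather than through a free enolate, because O1 is a β leaving group.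
- C11 is reduced under direction by the free C1 hydroxyl.

Assumption: 2 and 33 are bought as 0.5 M THF solutions, and 6 and 22 are commercial.

Step 1
Reactants: 1 3,4-dibromofuran; 2 4-ethoxy-4-oxobutylzinc bromide
Product: 3 ethyl 4-(4-bromofuran-3-yl)butanoate
Conditions: 1 (1.5 equiv), 2, PdCl2(dppf) (3 mol %), THF, 50 °C
Reagents that add atoms: none
Why: Negishi sp2–sp3 cross-coupling: the two C–Br bonds of 1 are equivalent, and an excess of 1 together with the slower oxidative addition of the alkylated, more electron-rich monobromide should stop the reaction after one coupling, while dppf favours reductive elimination over β-hydride elimination.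

Step 2
Reactants: 3 ethyl 4-(4-bromofuran-3-yl)butanoate
Product: 4 ethyl 4-(4-ethylfuran-3-yl)butanoate
Conditions: Et2Zn, PdCl2(dppf) (5 mol %), THF, 60 °C
Reagents that add atoms: diethylzinc, CC[Zn]CC
Why: Second Negishi coupling on the remaining β-bromide; diethylzinc tolerates the ester and the same ligand keeps ethyl transfer ahead of β-hydride elimination.

Step 3
Reactants: 4 ethyl 4-(4-ethylfuran-3-yl)butanoate
Product: 5 4-(4-ethylfuran-3-yl)butanoic acid
Conditions: LiOH, THF/H2O, rt; then 1 M HCl to pH 4, 0 °C
Reagents that add atoms: lithium hydroxide, [Li+].[OH-]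
Why: Saponification of an unhindered ethyl ester; the furan is inert to hydroxide and sees cold dilute acid only briefly.

Step 4
Reactants: 6 N-benzyloxycarbonyl-L-aspartic anhydride
Product: 8 (4S)-4-(benzyloxycarbonylamino)dihydrofuran-2(3H)-one, via hydroxy acid 7 (not isolated)
Conditions: NaBH4, THF, 0 °C to rt; then 6 M HCl, EtOH, rt
Reagents that add atoms: none
Why: Regioselective borohydride reduction of a cyclic anhydride at the more electrophilic carbonyl beside the carbamate-bearing carbon, then acid-catalysed lactonisation; the aspartate α-carbon (future C3) is untouched, the α-carboxyl becomes C18 and the side-chain carboxyl C1.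

Step 5
Reactants: 8 (4S)-4-(benzyloxycarbonylamino)dihydrofuran-2(3H)-one
Product: 9 benzyl N-[(2S)-1-hydroxy-4-[methoxy(methyl)amino]-4-oxobutan-2-yl]carbamate
Conditions: MeNH(OMe)·HCl, AlMe3, CH2Cl2, 0 °C to rt
Reagents that add atoms: N,O-dimethylhydroxylamine hydrochloride, CNOC.Cl
Why: Weinreb aminolysis of a lactone by the aluminium amide frees O18 and stores C1 as an amide that cannot over-add and is far less prone than a ketone to β-elimination of nitrogen.

Step 6
Reactants: 9 hydroxy Weinreb amide
Product: 10 benzyl N-[(2S)-1-(tert-butyldiphenylsilyloxy)-4-[methoxy(methyl)amino]-4-oxobutan-2-yl]carbamate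
Conditions: t-BuPh2SiCl, imidazole, DMF, rt
Reagents that add atoms: tert-butyl(chloro)diphenylsilane, CC(C)(C)[Si](Cl)(c1ccccc1)c1ccccc1
Why: Imidazole-promoted silylation of a primary alcohol, done at once to prevent relactonisation; this silyl group is chosen because it outlasts the later release of SiEt3 from O1.

Step 7
Reactants: 10 silylated carbamate
Product: 11 (3S)-3-amino-4-(tert-butyldiphenylsilyloxy)-N-methoxy-N-methylbutanamide
Conditions: H2 (1 atm), Pd/C, EtOAc/MeOH, rt
Reagents that add atoms: none
Why: Hydrogenolysis of the benzyl carbamate followed by spontaneous decarboxylation; the silyl ether and the N–O bond of the Weinreb amide survive palladium on carbon at one atmosphere.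

Step 8
Reactants: 5 4-(4-ethylfuran-3-yl)butanoic acid; 11 amine
Product: 12 N-[(2S)-1-(tert-butyldiphenylsilyloxy)-4-[methoxy(methyl)amino]-4-oxobutan-2-yl]-4-(4-ethylfuran-3-yl)butanamide
Conditions: EDC·HCl, HOBt, CH2Cl2, 0 °C to rt
Reagents that add atoms: none
Why: Carbodiimide/HOBt amide coupling of an unhindered acid with a primary amine; no stereocentre lies α to the activated carbonyl.

Step 9
Reactants: 12 furan amide
Product: 13 4-(2,5-dibromo-4-ethylfuran-3-yl)-N-[(2S)-1-(tert-butyldiphenylsilyloxy)-4-[methoxy(methyl)amino]-4-oxobutan-2-yl]butanamide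
Conditions: NBS (2.1 equiv), dry DMF, −20 to 0 °C, dark
Reagents that add atoms: N-bromosuccinimide, O=C1CCC(=O)N1Br
Why: Electrophilic aromatic bromination: the two α positions of a 3,4-dialkylfuran are electronically and sterically alike, so both are filled on purpose and the choice between them is left to the ring closure of step 10.

Step 10
Reactants: 13 dibromofuran amide
Product: 14 (3S)-3-(2-bromo-3-ethyl-7-oxo-4,5,6,7-tetrahydro-8H-furo[2,3-b]azepin-8-yl)-4-(tert-butyldiphenylsilyloxy)-N-methoxy-N-methylbutanamide
Conditions: CuI (20 mol %), MeNHCH2CH2NHMe (40 mol %), K3PO4, toluene, 100 °C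
Reagents that add atoms: none
Why: Intramolecular Goldberg amidation (copper/diamine catalysis, established for 2-bromofurans): only the C9a bromide can be reached by the amide nitrogen through a seven-membered ring, so ring A closes regiospecifically and the C11 bromide is a bystander, while the heterogeneous phosphate base leaves the Weinreb amide and C3 alone.

Step 11
Reactants: 14 bromo furoazepinone
Product: 15 (3S)-4-(tert-butyldiphenylsilyloxy)-3-(3-ethyl-7-oxo-4,5,6,7-tetrahydro-8H-furo[2,3-b]azepin-8-yl)-N-methoxy-N-methylbutanamide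
Conditions: Pd(PPh3)4 (5 mol %), HCO2Na, DMF, 80 °C
Reagents that add atoms: none
Why: Palladium-catalysed transfer hydrodehalogenation with formate (oxidative addition at the activated α-bromide, decarboxylation to a palladium hydride, reductive elimination) removes the placeholder without touching the furan π system.

Step 12
Reactants: 15 furoazepinone Weinreb amide
Product: 16 8-[(2S)-1-(tert-butyldiphenylsilyloxy)-4-oxopentan-2-yl]-3-ethyl-4,5,6,8-tetrahydro-7H-furo[2,3-b]azepin-7-one
Conditions: MeMgBr, THF, −20 to 0 °C
Reagents that add atoms: methylmagnesium bromide, C[Mg]Br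
Why: Weinreb ketone synthesis: the chelated tetrahedral magnesium adduct prevents over-addition and the less electrophilic lactam is not attacked at low temperature; the new methyl group is C12.

Step 13
Reactants: 16 methyl ketone
Product: 17 8-[(2S)-1-(tert-butyldiphenylsilyloxy)-4-(triethylsilyloxy)pent-4-en-2-yl]-3-ethyl-4,5,6,8-tetrahydro-7H-furo[2,3-b]azepin-7-one
Conditions: LiN(i-Pr)2, Et3SiCl (present from the start), THF, −78 °C; Et3N, pentane work-up
Reagents that add atoms: chlorotriethylsilane, CC[Si](Cl)(CC)CC
Why: Kinetic enolisation of a methyl ketone at the unhindered CH3 with a bulky amide base under internal quench gives the terminal silyl enol ether before equilibration to the C2 enolate, which would expel the lactam nitrogen, can set in.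

Step 14
Reactants: 17 silyl enol ether precursor
Product: 20 tricyclic enamide lactam ketone (rings A/B/C; C5 lactam; C9=C9a; C11=O; 1S,3S,10R; O1-SiEt3; O18-SiPh2t-Bu), via oxanorbornene cycloadduct 18 (not isolated), via acyliminium alkoxide zwitterion 19 (not isolated)
Conditions: toluene (0.01 M, degassed), 2,6-di-tert-butyl-4-methylphenol (10 mol %), silanised sealed tube, 170 °C
Reagents that add atoms: none
Why: Intramolecular Diels–Alder reaction of the furan followed by nitrogen-assisted opening of the oxygen bridge: the diene C9a=C9–C10=C11 adds suprafacially to C1=C12 to give oxanorbornene 18, the lactam nitrogen expels the C9a–O bond to give zwitterion 19, and a 1,2-shift of hydrogen from C11 to C10 (or the equivalent proton relay) ends irreversibly at the C9=C9a enamide and the C11 ketone, which pulls the reversible cycloaddition of two electron-rich partners forward. The closest known reaction type is the thermal cycloaddition–rearrangement cascade of N-(but-3-enyl)-2-amidofurans to hexahydroindolinones, established for 3-substituted butenyl tethers that build a quaternary carbon at this very position and for furans fused to a seven-membered nitrogen ring; the silyl enol ether is a more electron-rich member of that alkene class. Ring B closes as a five-membered ring through C9a–C1 with the three-atom tether N4–C3–C2 on the side of the oxygen bridge (exo), the only orientation so short a tether allows, and ring C is closed by the [4+2] bond pair itself (C9a–C1 plus C11–C12). C1 is controlled by C3: A(1,3) strain with the lactam C5=O turns H3 into the amide plane and the C18 arm pseudoaxial on the nascent pyrrolidine, and the transition state that keeps this arm on the furan-oxygen side, away from the endo silyloxy group and the C8 methylene, places O1 anti to C18. C10 is set by the hydrogen shift on the face opposite the departing bridge oxygen, that is syn to O1, which puts ethyl anti to O1; this is also the thermodynamic position (ethyl pseudoaxial, free of A(1,2) strain with C8), so equilibration beside the ketone does no harm. The step needs the cascade to outrun hydrolysis of the enol ether and loss of Et3SiOH from the β-silyloxy ketone (aromatisation): the ring-fused lactam holds the nitrogen substituent over the furan, no other π bond is within reach, and dilute, strictly neutral conditions in silanised glass remove the catalysts of both side reactions.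

Step 15
Reactants: 20 tricyclic enamide lactam ketone
Product: 21 C11-trimethylsilyl enol ether (C11=C12) of 20
Conditions: LiN(i-Pr)2, Me3SiCl (present from the start), THF, −78 °C; Et3N, cold NaHCO3 work-up
Reagents that add atoms: chlorotrimethylsilane, C[Si](C)(C)Cl
Why: Kinetic enolisation under internal quench: the bulky base takes the axial C12 proton rather than the tertiary, pseudoequatorial and poorly aligned C10 proton, and the silyl chloride already present captures the enolate before it can expel the β-silyloxy group at C1.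

Step 16
Reactants: 21 C11-trimethylsilyl enol ether; 22 methyl 2-bromopropanoate
Product: 24 β-hydroxy keto ester (free C1-OH; C11=O; 12S side chain CH(CH3)CO2Me; C13 unassigned), via triethylsilyl keto ester 23 (not isolated)
Conditions: 22 (3 equiv), Ir(ppy)3 (1 mol %), 2,6-lutidine, MeCN, blue LED, rt; then HF·pyridine, pyridine, 0 °C
Reagents that add atoms: none
Why: Photoredox radical alkylation of a silyl enol ether with an α-bromo ester (the electrophilic radical adds to the electron-rich C12, the α-silyloxy radical is oxidised and loses silicon) forms C12–C13 without an anionic intermediate that could eliminate O1; the radical enters the boat-shaped 1,4-diene on its convex face anti to the pseudoaxial O1 substituent, and buffered fluoride then frees the tertiary SiEt3 ether selectively over the primary SiPh2t-Bu ether.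

Step 17
Reactants: 24 β-hydroxy keto ester
Product: 26 lactone D compound (cis-fused; 11R,12R; free C1-OH; both C13 epimers), via anti-diol ester 25 (not isolated)
Conditions: Me4NBH(OAc)3, MeCN/AcOH, −30 to 0 °C; then PPTS (cat.), toluene, 60 °C
Reagents that add atoms: none
Why: Evans–Saksena hydroxyl-directed reduction: the pseudoaxial C1 hydroxyl binds boron and hands hydride to C11 from its own face, giving the anti-1,3-diol with O11 cis to the C12 side chain, so that acid-catalysed lactonisation closes the cis-fused lactone D.

Step 18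
Reactants: 26 lactone D compound (C13 epimers)
Product: 28 lactone D compound with 13S methyl (H11/H12/H13 all cis), via dilithium alkoxide enolate 27 (not isolated)
Conditions: LiN(i-Pr)2 (2.4 equiv), THF, −78 °C; then 2,6-di-tert-butyl-4-methylphenol, −78 °C
Reagents that add atoms: none
Why: Deprotonation and kinetic protonation of a lactone enolate: the planar C13 of the cis-fused bicycle is protonated by the bulky phenol on the open convex face (the face of H11 and H12), which turns the methyl group to the concave side as in the target whichever epimer is used.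

Step 19
Reactants: 28 lactone D compound (13S)
Product: 29 C18 primary alcohol (C1-OH also free)
Conditions: Bu4NF, AcOH, THF, 0 °C to rt
Reagents that add atoms: none
Why: Fluoride desilylation buffered with acetic acid, so that the medium is not basic enough to epimerise C13.

Step 20
Reactants: 29 C18 primary alcohol
Product: 30 C18 aldehyde
Conditions: Dess–Martin periodinane, NaHCO3, CH2Cl2, 0 °C
Reagents that add atoms: none
Why: Dess–Martin oxidation of the only oxidisable alcohol under buffered conditions; the tertiary C1-OH is inert and the configurationally sensitive α-amido aldehyde is used without purification.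

Step 21
Reactants: 30 C18 aldehyde
Product: 31 C18 carboxylic acid
Conditions: NaClO2, NaH2PO4, 2-methyl-2-butene, t-BuOH/H2O, 0 °C to rt
Reagents that add atoms: sodium chlorite, [Na+].[O-]Cl=O
Why: Pinnick oxidation: the weakly acidic buffer does not enolise the aldehyde and the alkene scavenges hypochlorous acid before it can attack the enamide.

Step 22
Reactants: 31 C18 carboxylic acid
Product: 32 S-ethyl C18 thioester
Conditions: EtSH, EDC·HCl, DMAP (10 mol %), CH2Cl2, 0 °C
Reagents that add atoms: ethanethiol, CCS
Why: Steglich-type carbodiimide thioesterification at low temperature; O1 is trans to C18 on ring B and cannot lactonise onto the activated acid.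

Step 23
Reactants: 32 S-ethyl C18 thioester; 33 (R)-(3-methoxy-2-methyl-3-oxopropyl)zinc bromide
Product: 34 γ-keto ester (C18=O; 20S)
Conditions: 33 (3 equiv), PdCl2(PPh3)2 (10 mol %), toluene/THF, rt
Reagents that add atoms: none
Why: Fukuyama coupling: palladium inserts into the C–S bond and the mild zinc homoenolate transfers its alkyl group to give the ketone without touching lactone, lactam or methyl ester; C20 arrives with the reagent, whose stereocentre is not the metal-bearing carbon, and α-amido thioesters are known to couple without epimerisation.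

Step 24
Reactants: 34 γ-keto ester
Product: 36 bis-lactone lactam (5-oxo derivative of the target), via hydroxy ester 35 (not isolated)
Conditions: LiBH(s-Bu)3, THF, −78 °C; then AcOH, −78 °C; PPTS (cat.), CH2Cl2, rt
Reagents that add atoms: none
Why: Felkin–Anh-controlled reduction with a bulky borohydride: hydride attacks C18 anti to the C3–N4 bond and gives the syn N4/O18 relationship (18S), the γ-hydroxy ester lactonises to the cis-disubstituted ring E because C20 is already S, and a ketone is reduced far faster than a lactone at −78 °C.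

Step 25
Reactants: 36 bis-lactone lactam
Product: 37 C5 thiolactam
Conditions: Lawesson's reagent, THF, 50 °C
Reagents that add atoms: Lawesson's reagent, COc1ccc(cc1)P1(=S)SP(=S)(S1)c1ccc(OC)cc1
Why: Thionation with Lawesson's reagent is selective for the more nucleophilic lactam carbonyl over lactone carbonyls, and the hindered tertiary carbinol is not expected to react at this temperature.

Step 26
Reactants: 37 C5 thiolactam
Product: 38 target CNP0179500.1
Conditions: Raney Ni (washed neutral, aged in acetone), THF/EtOH, rt
Reagents that add atoms: none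
Why: Raney nickel desulfurisation of a thiolactam to the methylene group under neutral conditions is the standard lactone-tolerant way to deoxygenate a lactam, and acetone-aged nickel is used so that the tetrasubstituted C9=C9a enamine is not hydrogenated.

Compound list
1 | 3,4-dibromofuran | Brc1cocc1Br | starting material
2 | 4-ethoxy-4-oxobutylzinc bromide | CCOC(=O)CCC[Zn]Br | starting material
3 | ethyl 4-(4-bromofuran-3-yl)butanoate | CCOC(=O)CCCc1cocc1Br | intermediate
4 | ethyl 4-(4-ethylfuran-3-yl)butanoate | CCOC(=O)CCCc1cocc1CC | intermediate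
5 | 4-(4-ethylfuran-3-yl)butanoic acid | OC(=O)CCCc1cocc1CC | intermediate
6 | N-benzyloxycarbonyl-L-aspartic anhydride | O=C1C[C@H](NC(=O)OCc2ccccc2)C(=O)O1 | starting material
7 | (3S)-3-(benzyloxycarbonylamino)-4-hydroxybutanoic acid (not isolated) | OC(=O)C[C@H](NC(=O)OCc1ccccc1)CO | intermediate
8 | (4S)-4-(benzyloxycarbonylamino)dihydrofuran-2(3H)-one | O=C1C[C@H](NC(=O)OCc2ccccc2)CO1 | intermediate
9 | benzyl N-[(2S)-1-hydroxy-4-[methoxy(methyl)amino]-4-oxobutan-2-yl]carbamate | CON(C)C(=O)C[C@H](NC(=O)OCc1ccccc1)CO | intermediate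
10 | O-tert-butyldiphenylsilyl ether of 9 | CON(C)C(=O)C[C@H](NC(=O)OCc1ccccc1)CO[Si](c1ccccc1)(c1ccccc1)C(C)(C)C | intermediate
11 | (3S)-3-amino-4-(tert-butyldiphenylsilyloxy)-N-methoxy-N-methylbutanamide | CON(C)C(=O)C[C@H](N)CO[Si](c1ccccc1)(c1ccccc1)C(C)(C)C | intermediate
12 | secondary amide of 5 and 11 | CCc1cocc1CCCC(=O)N[C@H](CO[Si](c1ccccc1)(c1ccccc1)C(C)(C)C)CC(=O)N(C)OC | intermediate
13 | 2,5-dibromofuran amide | CCc1c(Br)oc(Br)c1CCCC(=O)N[C@H](CO[Si](c1ccccc1)(c1ccccc1)C(C)(C)C)CC(=O)N(C)OC | intermediate
14 | 2-bromo-3-ethylfuro[2,3-b]azepin-7-one, N8 side chain with Weinreb amide | CCc1c(Br)oc2c1CCCC(=O)N2[C@H](CO[Si](c1ccccc1)(c1ccccc1)C(C)(C)C)CC(=O)N(C)OC | intermediate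
15 | 3-ethylfuro[2,3-b]azepin-7-one, N8 side chain with Weinreb amide | CCc1coc2c1CCCC(=O)N2[C@H](CO[Si](c1ccccc1)(c1ccccc1)C(C)(C)C)CC(=O)N(C)OC | intermediate
16 | 3-ethylfuro[2,3-b]azepin-7-one, N8 side chain with methyl ketone | CCc1coc2c1CCCC(=O)N2[C@H](CO[Si](c1ccccc1)(c1ccccc1)C(C)(C)C)CC(C)=O | intermediate
17 | key-step precursor: furoazepinone with terminal triethylsilyl enol ether | CCc1coc2c1CCCC(=O)N2[C@H](CO[Si](c1ccccc1)(c1ccccc1)C(C)(C)C)CC(=C)O[Si](CC)(CC)CC | intermediate
18 | oxanorbornene cycloadduct (O bridge C9a–C11, tether exo, OSiEt3 endo; not isolated) | CCC1=C2CCCC(=O)N3[C@H](CO[Si](c5ccccc5)(c5ccccc5)C(C)(C)C)C[C@]4(O[Si](CC)(CC)CC)C[C@@H]1O[C@]234 | intermediate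
19 | N-acyliminium C11-alkoxide zwitterion (not isolated) | CCC1=C2CCCC(=O)[N+]3=C2[C@](O[Si](CC)(CC)CC)(C[C@H]3CO[Si](c4ccccc4)(c4ccccc4)C(C)(C)C)C[C@@H]1[O-] | intermediate
20 | key-step product: tricyclic enamide lactam with C11 ketone (1S,3S,10R) | CC[C@@H]1C2=C3N(C(=O)CCC2)[C@H](CO[Si](c4ccccc4)(c4ccccc4)C(C)(C)C)C[C@]3(O[Si](CC)(CC)CC)CC1=O | intermediate
21 | C11-trimethylsilyl enol ether (C11=C12) | CC[C@@H]1C2=C3N(C(=O)CCC2)[C@H](CO[Si](c4ccccc4)(c4ccccc4)C(C)(C)C)C[C@]3(O[Si](CC)(CC)CC)C=C1O[Si](C)(C)C | intermediate
22 | methyl 2-bromopropanoate (racemic) | COC(=O)C(C)Br | starting material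
23 | triethylsilyl keto ester (12S, C13 unassigned; not isolated) | CC[C@@H]1C2=C3N(C(=O)CCC2)[C@H](CO[Si](c4ccccc4)(c4ccccc4)C(C)(C)C)C[C@]3(O[Si](CC)(CC)CC)[C@H](C(C)C(=O)OC)C1=O | intermediate
24 | β-hydroxy keto ester | CC[C@@H]1C2=C3N(C(=O)CCC2)[C@H](CO[Si](c4ccccc4)(c4ccccc4)C(C)(C)C)C[C@]3(O)[C@H](C(C)C(=O)OC)C1=O | intermediate
25 | anti-1,3-diol ester (11R; not isolated) | CC[C@@H]1C2=C3N(C(=O)CCC2)[C@H](CO[Si](c4ccccc4)(c4ccccc4)C(C)(C)C)C[C@]3(O)[C@H](C(C)C(=O)OC)[C@@H]1O | intermediate
26 | lactone D compound, both C13 epimers | CC[C@@H]1C2=C3N(C(=O)CCC2)[C@H](CO[Si](c4ccccc4)(c4ccccc4)C(C)(C)C)C[C@]3(O)[C@H]2[C@@H]1OC(=O)C2C | intermediate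
27 | dilithium C1-alkoxide / lactone D enolate (not isolated) | CC[C@@H]1C2=C3N(C(=O)CCC2)[C@H](CO[Si](c4ccccc4)(c4ccccc4)C(C)(C)C)C[C@]3([O-])[C@H]2[C@@H]1OC([O-])=C2C.[Li+].[Li+] | intermediate
28 | lactone D compound, 13S | CC[C@@H]1C2=C3N(C(=O)CCC2)[C@H](CO[Si](c4ccccc4)(c4ccccc4)C(C)(C)C)C[C@]3(O)[C@H]2[C@@H]1OC(=O)[C@H]2C | intermediate
29 | C18 primary alcohol | CC[C@@H]1C2=C3N(C(=O)CCC2)[C@H](CO)C[C@]3(O)[C@H]2[C@@H]1OC(=O)[C@H]2C | intermediate
30 | C18 aldehyde | CC[C@@H]1C2=C3N(C(=O)CCC2)[C@H](C=O)C[C@]3(O)[C@H]2[C@@H]1OC(=O)[C@H]2C | intermediate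
31 | C18 carboxylic acid | CC[C@@H]1C2=C3N(C(=O)CCC2)[C@H](C(=O)O)C[C@]3(O)[C@H]2[C@@H]1OC(=O)[C@H]2C | intermediate
32 | S-ethyl C18 thioester | CC[C@@H]1C2=C3N(C(=O)CCC2)[C@H](C(=O)SCC)C[C@]3(O)[C@H]2[C@@H]1OC(=O)[C@H]2C | intermediate
33 | (R)-(3-methoxy-2-methyl-3-oxopropyl)zinc bromide | Br[Zn]C[C@H](C)C(=O)OC | starting material
34 | γ-keto ester (C18 ketone, 20S) | CC[C@@H]1C2=C3N(C(=O)CCC2)[C@H](C(=O)C[C@H](C)C(=O)OC)C[C@]3(O)[C@H]2[C@@H]1OC(=O)[C@H]2C | intermediate
35 | γ-hydroxy ester (18S,20S; not isolated) | CC[C@@H]1C2=C3N(C(=O)CCC2)[C@H]([C@@H](O)C[C@H](C)C(=O)OC)C[C@]3(O)[C@H]2[C@@H]1OC(=O)[C@H]2C | intermediate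
36 | bis-lactone lactam (5-oxo target) | CC[C@@H]1C2=C3N(C(=O)CCC2)[C@H]([C@@H]2C[C@H](C)C(=O)O2)C[C@]3(O)[C@H]2[C@@H]1OC(=O)[C@H]2C | intermediate
37 | bis-lactone thiolactam (5-thioxo target) | CC[C@@H]1C2=C3N(C(=S)CCC2)[C@H]([C@@H]2C[C@H](C)C(=O)O2)C[C@]3(O)[C@H]2[C@@H]1OC(=O)[C@H]2C | intermediate
38 | CNP0179500.1 (1S,3S,10R,11R,12R,13S,18S,20S) | CC[C@@H]1C2=C3N(CCCC2)[C@H]([C@@H]2C[C@H](C)C(=O)O2)C[C@]3(O)[C@H]2[C@@H]1OC(=O)[C@H]2C | target

Total step count: 26. Longest linear sequence: 23 steps (6 to 38, steps 4 to 26).

Steps most likely to fail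

1. Step 14.
- What may go wrong: neither partner is electron-poor, so the cycloaddition may be too slow or too unfavourable. Long heating would then end in hydrolysis or silyl migration of the enol ether, and the product may lose triethylsilanol and aromatise.
- Fallback (sets out from 16, returns at 20): boron takes the place of oxygen at C1 during the cycloaddition.
- The kinetic enolate of 16 (KN(SiMe3)2, PhNTf2, THF, −78 °C) should give the terminal enol triflate F1.
- Miyaura borylation (B2pin2, PdCl2(PPh3)2, PPh3, KOPh, toluene, 50 °C) should give the 1,1-disubstituted vinylboronate F2. Its alkene is no donor, carries no leaving group and has a lowered LUMO.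
- The same thermal cascade should give the C1-boryl tricyclic ketone F3, with boron endo and therefore anti to C18.
- NaBO3·4H2O in THF/H2O oxidises C–B to C–O with retention to the β-hydroxy ketone F4.
- Et3SiOTf/2,6-lutidine then returns 20.

2. Step 15.
- What may go wrong: expulsion of the C1 silyloxy group may follow deprotonation faster than silylation does (E1cB, then aromatisation), or the base may attack C10.
- Fallback (sets out from 20, returns at 24): the leaving group is turned into an oxide that cannot leave, the logic of β-hydroxy carbonyl dianion chemistry.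
- HF·pyridine converts 20 into the β-hydroxy ketone F4.
- Double deprotonation (LiN(i-Pr)2, 2.3 equiv, THF, −78 °C) followed by Me3SiCl should give the bis(trimethylsilyl) enol ether F5.
- Radical alkylation with 22 as in step 16 should give the trimethylsilyl keto ester F6, and the fluoride treatment delivers 24.

3. Step 16.
- What may go wrong: C12 sits beside the fully substituted C1, so addition of the secondary radical may be outrun by its reduction or dimerisation, or by attack on the enamide.
- Fallback (sets out from 21, returns at 26): the carbon is brought in as a smaller, unbranched acetate unit and the methyl group is added later by enolate chemistry.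
- Compound 21 and methyl bromoacetate should give the nor-methyl triethylsilyl keto ester F7.
- HF·pyridine gives the nor-methyl β-hydroxy keto ester F8.
- Directed reduction as in step 17 gives the nor-methyl diol ester F9, and lactonisation gives the nor-methyl lactone F10.
- LiN(i-Pr)2 (2.3 equiv) and then MeI methylate the enolate on its convex face. This gives the 13-epimer of 28, one of the two components of 26, which step 18 then inverts.

Further compounds
F1 | step 14 | terminal enol triflate of 16 | CCc1coc2c1CCCC(=O)N2[C@H](CO[Si](c1ccccc1)(c1ccccc1)C(C)(C)C)CC(=C)OS(=O)(=O)C(F)(F)F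
F2 | step 14 | 1,1-disubstituted vinylboronate (pinacol ester) | CCc1coc2c1CCCC(=O)N2[C@H](CO[Si](c1ccccc1)(c1ccccc1)C(C)(C)C)CC(=C)B1OC(C)(C)C(C)(C)O1
F3 | step 14 | C1-boryl tricyclic enamide lactam ketone | CC[C@@H]1C2=C3N(C(=O)CCC2)[C@H](CO[Si](c4ccccc4)(c4ccccc4)C(C)(C)C)C[C@]3(B4OC(C)(C)C(C)(C)O4)CC1=O
F4 | step 14 | β-hydroxy ketone (20 without SiEt3) | CC[C@@H]1C2=C3N(C(=O)CCC2)[C@H](CO[Si](c4ccccc4)(c4ccccc4)C(C)(C)C)C[C@]3(O)CC1=O
F5 | step 15 | bis(trimethylsilyl) enol ether | CC[C@@H]1C2=C3N(C(=O)CCC2)[C@H](CO[Si](c4ccccc4)(c4ccccc4)C(C)(C)C)C[C@]3(O[Si](C)(C)C)C=C1O[Si](C)(C)C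
F6 | step 15 | trimethylsilyl keto ester | CC[C@@H]1C2=C3N(C(=O)CCC2)[C@H](CO[Si](c4ccccc4)(c4ccccc4)C(C)(C)C)C[C@]3(O[Si](C)(C)C)[C@H](C(C)C(=O)OC)C1=O
F7 | step 16 | nor-methyl triethylsilyl keto ester | CC[C@@H]1C2=C3N(C(=O)CCC2)[C@H](CO[Si](c4ccccc4)(c4ccccc4)C(C)(C)C)C[C@]3(O[Si](CC)(CC)CC)[C@H](CC(=O)OC)C1=O
F8 | step 16 | nor-methyl β-hydroxy keto ester | CC[C@@H]1C2=C3N(C(=O)CCC2)[C@H](CO[Si](c4ccccc4)(c4ccccc4)C(C)(C)C)C[C@]3(O)[C@H](CC(=O)OC)C1=O
F9 | step 16 | nor-methyl diol ester | CC[C@@H]1C2=C3N(C(=O)CCC2)[C@H](CO[Si](c4ccccc4)(c4ccccc4)C(C)(C)C)C[C@]3(O)[C@H](CC(=O)OC)[C@@H]1O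
F10 | step 16 | nor-methyl lactone | CC[C@@H]1C2=C3N(C(=O)CCC2)[C@H](CO[Si](c4ccccc4)(c4ccccc4)C(C)(C)C)C[C@]3(O)[C@H]2[C@@H]1OC(=O)C2
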